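**Strategy.** The route rests on cutting the unfunctionalised C11–C12 ethano bridge between C9 of ring B and the C13 methine. Both carbons are primary and each lies one atom from a stereocentre, so both can be generated as primary radicals from homologous carboxylic acids. A crossed Kolbe electrolysis unites, in one operation and without protecting groups, the ring-A-corrected decalin acetic acid (C12 acid, obtained by ozonolytic excision of C17 and C13–C16 of andrographolide) with methyl hydrogen (R)-3-methylglutarate, two CO2 being expelled. The precursor is thus a γ-keto acid one carbon longer than the fragment it delivers; its C8 ketone later gives the C7=C8 methyl alkene through an enol triflate.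

Key step: step 4

Remark (assumption): labdane numbering is used. α/β describe the real configuration of the andrographolide series: the C20 methyl on C10 and the axial C19 on C4 are α, H-5 and H-9 are β. Andrographolide has an equatorial 3α-OH; the target has an axial 3β-OH. Andrographolide and methyl hydrogen (R)-3-methylglutarate are assumed to be bought as single enantiomers.

Step 1
Reactants: 1 andrographolide
Product: 3 3α,19-dihydroxy-8-oxo-13,14,15,16,17-pentanor-5β,9βH,10α-labdan-12-oic acid, via keto aldehyde 2 (not isolated)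
Conditions: O3, CH2Cl2/MeOH 1:1, −78 °C; Me2S, −78 °C → rt; solvent exchange; NaClO2, NaH2PO4, 2-methyl-2-butene, t-BuOH/H2O, 0 °C → rt
Reagents that add atoms: ozone [O-][O+]=O; sodium chlorite [Na+].[O-]Cl=O
Why: Ozonolysis should cleave both alkenes, C8=C17 to the C8 ketone and the alkylidene-lactone C12=C13 to the C12 aldehyde (expelling C17 and the C13–C16 lactone), and Pinnick oxidation of the crude aldehyde gives the acid without touching the alcohols or C9, which already holds its stable equatorial side chain.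

Step 2
Reactants: 3 3α,19-dihydroxy-8-oxo-13,14,15,16,17-pentanor-5β,9βH,10α-labdan-12-oic acid
Product: 4 19-hydroxy-3,8-dioxo-13,14,15,16,17-pentanor-5β,9βH,10α-labdan-12-oic acid
Conditions: aq. NaOCl (1.2 equiv), AcOH, 15–20 °C
Reagents that add atoms: none
Why: Hypochlorous acid in acetic acid oxidises secondary alcohols much faster than primary ones (selective hypochlorite oxidation of a 1,3-diol), so the 3α-OH should become the ketone while the neopentyl 19-OH survives; no alkene remains to be chlorinated and the acidic medium suppresses retro-aldol loss of C19.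

Step 3
Reactants: 4 19-hydroxy-3,8-dioxo-13,14,15,16,17-pentanor-5β,9βH,10α-labdan-12-oic acid
Product: 5 3β,19-dihydroxy-8-oxo-13,14,15,16,17-pentanor-5β,9βH,10α-labdan-12-oic acid
Conditions: Me4NBH(OAc)3 (5 equiv), MeCN/AcOH 1:1, −30 → 0 °C
Reagents that add atoms: none
Why: In this Evans–Saksena hydroxyl-directed reduction the 19-OH binds boron and delivers hydride through a six-membered transition state to the α face of C3, over which the axial C19 sits, so the new C3 stereocentre should carry the axial 3β-OH anti to C19, while the undirected C8 ketone is not reduced by triacetoxyborohydride.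

Step 4
Reactants: 5 3β,19-dihydroxy-8-oxo-13,14,15,16,17-pentanor-5β,9βH,10α-labdan-12-oic acid; 6 methyl hydrogen (R)-3-methylglutarate
Product: 7 methyl (13R)-3β,19-dihydroxy-8-oxo-17-nor-5β,9βH,10α-labdan-15-oate
Conditions: 6 (6 equiv), NaOMe (5 mol% of total acid), MeOH, Pt anode/Pt cathode, undivided cell, 0.2–0.3 A cm−2, 35–45 °C, until slightly basic
Reagents that add atoms: none
Why: Anodic one-electron oxidation of the two carboxylates on platinum gives acyloxy radicals that lose CO2, and the resulting primary radicals, C11 on the decalin and C12 on the ester chain, combine at the electrode surface to form the C11–C12 bond. The closest known reaction type is the crossed (mixed) Kolbe electrolysis of an alkanoic or γ-keto acid with a methyl hydrogen alkanedioate. No ring is closed and no stereocentre is created: C9 and C13 each sit next to, not at, a radical centre and are carried through unchanged, C9 remaining in its thermodynamically preferred equatorial arrangement α to the ketone. The step needs cross-coupling over homo-coupling, and radical combination over further oxidation to a cation or 1,2-acyl shift of the β-keto radical onto C8. These are secured by the six-fold excess of inexpensive 6 (statistical bias; its dimer is a simple diester), by high current density in weakly acidic methanol, which keeps the radical concentration at the anode high, and by both radicals being primary and unstabilised. Free hydroxyls, the ketone and the ester should be inert at a carboxylate-covered platinum anode.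

Step 5
Reactants: 7 methyl (13R)-3β,19-dihydroxy-8-oxo-17-nor-5β,9βH,10α-labdan-15-oate
Product: 8 methyl (13R)-19-acetoxy-3β-hydroxy-8-oxo-17-nor-5β,9βH,10α-labdan-15-oate
Conditions: Ac2O (1.3 equiv), pyridine, 0 °C → rt
Reagents that add atoms: acetic anhydride CC(=O)OC(C)=O
Why: Selective O-acylation: the primary 19-OH should be acetylated while the axial 3β-OH, flanked by the quaternary C4, is inert without an acyl-transfer catalyst.

Step 6
Reactants: 8 methyl (13R)-19-acetoxy-3β-hydroxy-8-oxo-17-nor-5β,9βH,10α-labdan-15-oate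
Product: 10 methyl (13R)-19-acetoxy-3β-hydroxy-8-(trifluoromethylsulfonyloxy)-17-nor-5β,9βH,10α-labd-7-en-15-oate, via dipotassium alkoxide enolate 9 (not isolated)
Conditions: KHMDS (2.1 equiv), THF, −78 °C; PhNTf2 (1.2 equiv), −78 → −20 °C
Reagents that add atoms: N-phenylbis(trifluoromethanesulfonimide) O=S(=O)(N(c1ccccc1)S(=O)(=O)C(F)(F)F)C(F)(F)F; KHMDS C[Si](C)(C)[N-][Si](C)(C)C.[K+] (potassium in 9 only)
Why: Kinetic deprotonation should remove the unhindered axial C7–H rather than the tertiary C9–H, and the C7=C8 enolate is O-sulfonylated (regioselective enol triflate formation), while the second equivalent of base holds the hindered 3β-OH as an alkoxide that is anti to C19 (no acyl transfer) and too hindered to be sulfonylated.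

Step 7
Reactants: 10 methyl (13R)-19-acetoxy-3β-hydroxy-8-(trifluoromethylsulfonyloxy)-17-nor-5β,9βH,10α-labd-7-en-15-oate
Product: 11 methyl (13R)-19-acetoxy-3β-hydroxy-5β,9βH,10α-labd-7-en-15-oate
Conditions: MeZnCl (4 equiv), Pd(PPh3)4 (5 mol%), THF, 50 °C
Reagents that add atoms: methylzinc chloride C[Zn]Cl
Why: Negishi coupling of the alkenyl triflate should replace OTf by the C17 methyl with the alkene fixed at C7=C8, the organozinc tolerating both esters and the free hydroxyl, which only consumes one equivalent.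

Step 8
Reactants: 11 methyl (13R)-19-acetoxy-3β-hydroxy-5β,9βH,10α-labd-7-en-15-oate
Product: 12 (13R)-19-acetoxy-3β-hydroxy-5β,9βH,10α-labd-7-en-15-oic acid
Conditions: LiI (8 equiv), pyridine, reflux; then 1 M HCl
Reagents that add atoms: none
Why: Iodide should dealkylate the methyl ester by SN2 attack at the O-methyl carbon (nucleophilic ester dealkylation), a path closed to the acetate because its alkyl carbon C19 is neopentyl, so the acid is released with the 19-acetate in place.

**Compound list**

1 | andrographolide (3α,14S,19-trihydroxy-5β,9βH,10α-labda-8(17),12E-dien-16,15-olide) | OC[C@@]1(C)[C@H]2CCC(=C)[C@@H](C/C=C3/C(=O)OC[C@H]3O)[C@]2(C)CC[C@H]1O | starting material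
2 | 3α,19-dihydroxy-8-oxo-13,14,15,16,17-pentanor-5β,9βH,10α-labdan-12-al (keto aldehyde) | OC[C@@]1(C)[C@H]2CCC(=O)[C@@H](CC=O)[C@]2(C)CC[C@H]1O | intermediate
3 | 3α,19-dihydroxy-8-oxo-13,14,15,16,17-pentanor-5β,9βH,10α-labdan-12-oic acid | OC[C@@]1(C)[C@H]2CCC(=O)[C@@H](CC(=O)O)[C@]2(C)CC[C@H]1O | intermediate
4 | 19-hydroxy-3,8-dioxo-13,14,15,16,17-pentanor-5β,9βH,10α-labdan-12-oic acid | OC[C@@]1(C)[C@H]2CCC(=O)[C@@H](CC(=O)O)[C@]2(C)CCC1=O | intermediate
5 | 3β,19-dihydroxy-8-oxo-13,14,15,16,17-pentanor-5β,9βH,10α-labdan-12-oic acid (3-OH axial, anti to C19) | OC[C@@]1(C)[C@H]2CCC(=O)[C@@H](CC(=O)O)[C@]2(C)CC[C@@H]1O | intermediate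
6 | methyl hydrogen (R)-3-methylglutarate, (3R)-5-methoxy-3-methyl-5-oxopentanoic acid | COC(=O)C[C@H](C)CC(=O)O | starting material
7 | methyl (13R)-3β,19-dihydroxy-8-oxo-17-nor-5β,9βH,10α-labdan-15-oate | OC[C@@]1(C)[C@H]2CCC(=O)[C@@H](CC[C@@H](C)CC(=O)OC)[C@]2(C)CC[C@@H]1O | intermediate
8 | methyl (13R)-19-acetoxy-3β-hydroxy-8-oxo-17-nor-5β,9βH,10α-labdan-15-oate | CC(=O)OC[C@@]1(C)[C@H]2CCC(=O)[C@@H](CC[C@@H](C)CC(=O)OC)[C@]2(C)CC[C@@H]1O | intermediate
9 | dipotassium salt of 8: 3β-alkoxide and C7=C8 enolate | CC(=O)OC[C@@]1(C)[C@H]2CC=C([O-])[C@@H](CC[C@@H](C)CC(=O)OC)[C@]2(C)CC[C@@H]1[O-].[K+].[K+] | intermediate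
10 | methyl (13R)-19-acetoxy-3β-hydroxy-8-(trifluoromethylsulfonyloxy)-17-nor-5β,9βH,10α-labd-7-en-15-oate | CC(=O)OC[C@@]1(C)[C@H]2CC=C(OS(=O)(=O)C(F)(F)F)[C@@H](CC[C@@H](C)CC(=O)OC)[C@]2(C)CC[C@@H]1O | intermediate
11 | methyl (13R)-19-acetoxy-3β-hydroxy-5β,9βH,10α-labd-7-en-15-oate | CC(=O)OC[C@@]1(C)[C@H]2CC=C(C)[C@@H](CC[C@@H](C)CC(=O)OC)[C@]2(C)CC[C@@H]1O | intermediate
12 | (13R)-19-acetoxy-3β-hydroxy-5β,9βH,10α-labd-7-en-15-oic acid | CC(=O)OC[C@@]1(C)[C@H]2CC=C(C)[C@@H](CC[C@@H](C)CC(=O)O)[C@]2(C)CC[C@@H]1O | target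

**Total step count:** 8. **Longest linear sequence:** 8 steps (1 → 12); 6 is used as purchased.

**Steps most likely to fail**

1. Step 4 (crossed Kolbe coupling). Symmetrical coupling of each acid, two-electron oxidation of the C11 radical to a cation, or its 1,2-acyl shift may outweigh cross-combination. The fallback sets out from 5 and returns at 7, and changes the union from radical–radical to radical–acceptor. Photocatalytic dehydrodecarboxylation of 5 (9-mesitylacridine cat., Co(dmgH)2(py)Cl cat., 400 nm, CH2Cl2) would turn the C11 radical into the exocyclic enone 3β,19-dihydroxy-12,13,14,15,16,17-hexanor-5β,10α-labd-9(11)-en-8-one F1. Separately, 6 would be condensed with N-hydroxyphthalimide (DIC, DMAP cat., CH2Cl2) to its redox-active ester 1-(1,3-dioxoisoindolin-2-yl) 5-methyl (3S)-3-methylpentanedioate F2 (same spatial arrangement as 6; the descriptor changes by priority only). Reductive decarboxylative Giese addition (Ru(bpy)3Cl2 cat., Hantzsch ester, i-Pr2NEt, CH2Cl2, blue LEDs) of the C12 radical from F2 to C11 of F1, followed by DBU to equilibrate C9 to the equatorial epimer, should give 7.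

2. Step 3 (directed reduction). Hydride delivery from the 19-O–boron species may be incomplete or poorly face-selective, or the C8 ketone may be reduced in part. The fallback sets out from 3 and returns at 11; it postpones the C3 inversion until C8 is no longer a ketone and then uses a bulky external hydride. Crossed Kolbe coupling of 3 with 6 (conditions of step 4) would give methyl (13R)-3α,19-dihydroxy-8-oxo-17-nor-5β,9βH,10α-labdan-15-oate F3. Ac2O, DMAP and pyridine would give its diacetate, methyl (13R)-3α,19-diacetoxy-8-oxo-17-nor-5β,9βH,10α-labdan-15-oate F4. KHMDS and PhNTf2 would give the enol triflate methyl (13R)-3α,19-diacetoxy-8-(trifluoromethylsulfonyloxy)-17-nor-5β,9βH,10α-labd-7-en-15-oate F5, and MeZnCl with Pd(PPh3)4 would give methyl (13R)-3α,19-diacetoxy-5β,9βH,10α-labd-7-en-15-oate F6. K2CO3 in MeOH would free the diol methyl (13R)-3α,19-dihydroxy-5β,9βH,10α-labd-7-en-15-oate F7, and AcCl with 2,4,6-collidine at −78 °C would acetylate the primary hydroxyl to methyl (13R)-19-acetoxy-3α-hydroxy-5β,9βH,10α-labd-7-en-15-oate F8. Dess–Martin periodinane would give methyl (13R)-19-acetoxy-3-oxo-5β,9βH,10α-labd-7-en-15-oate F9. L-Selectride (THF, −78 °C), attacking the 4,4-disubstituted ketone from the equatorial direction, should then give the axial alcohol 11.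

3. Step 8 (ester dealkylation). Dealkylation by iodide may be slow, and prolonged heating in pyridine may cost the acetate. The fallback sets out from 11 and returns at 12. Both esters would be hydrolysed (LiOH, THF/MeOH/H2O, 40 °C) to (13R)-3β,19-dihydroxy-5β,9βH,10α-labd-7-en-15-oic acid F10. The primary 19-OH would then be acetylated selectively (Ac2O, pyridine, 0 °C; NaHCO3 work-up to hydrolyse any mixed anhydride), the axial 3β-OH being inert.

**Further compounds**

F1 | step 4 | 3β,19-dihydroxy-12,13,14,15,16,17-hexanor-5β,10α-labd-9(11)-en-8-one | OC[C@@]1(C)[C@H]2CCC(=O)C(=C)[C@]2(C)CC[C@@H]1O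
F2 | step 4 | 1-(1,3-dioxoisoindolin-2-yl) 5-methyl (3S)-3-methylpentanedioate | COC(=O)C[C@H](C)CC(=O)ON1C(=O)c2ccccc2C1=O
F3 | step 3 | methyl (13R)-3α,19-dihydroxy-8-oxo-17-nor-5β,9βH,10α-labdan-15-oate | OC[C@@]1(C)[C@H]2CCC(=O)[C@@H](CC[C@@H](C)CC(=O)OC)[C@]2(C)CC[C@H]1O
F4 | step 3 | methyl (13R)-3α,19-diacetoxy-8-oxo-17-nor-5β,9βH,10α-labdan-15-oate | CC(=O)OC[C@@]1(C)[C@H]2CCC(=O)[C@@H](CC[C@@H](C)CC(=O)OC)[C@]2(C)CC[C@H]1OC(C)=O
F5 | step 3 | methyl (13R)-3α,19-diacetoxy-8-(trifluoromethylsulfonyloxy)-17-nor-5β,9βH,10α-labd-7-en-15-oate | CC(=O)OC[C@@]1(C)[C@H]2CC=C(OS(=O)(=O)C(F)(F)F)[C@@H](CC[C@@H](C)CC(=O)OC)[C@]2(C)CC[C@H]1OC(C)=O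
F6 | step 3 | methyl (13R)-3α,19-diacetoxy-5β,9βH,10α-labd-7-en-15-oate | CC(=O)OC[C@@]1(C)[C@H]2CC=C(C)[C@@H](CC[C@@H](C)CC(=O)OC)[C@]2(C)CC[C@H]1OC(C)=O
F7 | step 3 | methyl (13R)-3α,19-dihydroxy-5β,9βH,10α-labd-7-en-15-oate | OC[C@@]1(C)[C@H]2CC=C(C)[C@@H](CC[C@@H](C)CC(=O)OC)[C@]2(C)CC[C@H]1O
F8 | step 3 | methyl (13R)-19-acetoxy-3α-hydroxy-5β,9βH,10α-labd-7-en-15-oate | CC(=O)OC[C@@]1(C)[C@H]2CC=C(C)[C@@H](CC[C@@H](C)CC(=O)OC)[C@]2(C)CC[C@H]1O
F9 | step 3 | methyl (13R)-19-acetoxy-3-oxo-5β,9βH,10α-labd-7-en-15-oate | CC(=O)OC[C@@]1(C)[C@H]2CC=C(C)[C@@H](CC[C@@H](C)CC(=O)OC)[C@]2(C)CCC1=O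
F10 | step 8 | (13R)-3β,19-dihydroxy-5β,9βH,10α-labd-7-en-15-oic acid | OC[C@@]1(C)[C@H]2CC=C(C)[C@@H](CC[C@@H](C)CC(=O)O)[C@]2(C)CC[C@@H]1O
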